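**Strategy.** Everything rests on cutting the bond between the vinylic CH and the quaternary O-bearing carbon of the dimethylpyran ring fused to ring A. This exposes an isopropyl ether on O7 and a terminal alkyne on C8: the tertiary C–H of the ether sits 1,5 to the internal alkyne carbon. A PtI4-catalysed hydride shift followed by carbon–carbon closure isomerises this pair into the chromene ring in one operation, with no atom lost. The precursor is a fully substituted 8-ethynyl-7-isopropoxyflavone, built by para-Claisen–Cope prenylation, enolate acylation, diketone alkylation and cyclodehydration; the oxepine is closed afterwards by copper-catalysed O-vinylation.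

Key step: step 14

Remark: the target has no stereocentre and no stereogenic double bond, so no stereocontrol is needed; intermediates that carry a stereocentre are racemic or diastereomeric mixtures that converge. Flavone numbering (O1, C2–C8, primed positions on ring B) is used for all flavone-stage compounds.

**Step 1**
Reactants: 1 2,4,6-trihydroxyacetophenone
Product: 2 1-(2,6-dihydroxy-4-isopropoxyphenyl)ethanone
Conditions: 2-bromopropane (1.1 equiv), K2CO3, DMF, 50 °C
Reagents that add atoms: 2-bromopropane, CC(C)Br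
Why: Williamson etherification, in which the 4-hydroxyl is the only one not hydrogen-bonded to the acetyl carbonyl and is the most acidic, so one equivalent of the secondary bromide should alkylate it selectively.

**Step 2**
Reactants: 2 1-(2,6-dihydroxy-4-isopropoxyphenyl)ethanone
Product: 3 1-[2-hydroxy-4-isopropoxy-6-(methoxymethoxy)phenyl]ethanone
Conditions: MOMCl (1.05 equiv), iPr2NEt, CH2Cl2, 0 °C
Reagents that add atoms: chloromethyl methyl ether, COCCl
Why: MOM acetal formation by O-alkylation, in which the two chelated hydroxyls are equivalent and the one that remains is locked in a hydrogen bond to the carbonyl, so the reaction should stop at the mono-ether.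

**Step 3**
Reactants: 3 1-[2-hydroxy-4-isopropoxy-6-(methoxymethoxy)phenyl]ethanone
Product: 4 1-[4-isopropoxy-2-(methoxymethoxy)-6-(3-methylbut-2-enyloxy)phenyl]ethanone
Conditions: prenyl bromide, K2CO3, DMF, 60 °C
Reagents that add atoms: prenyl bromide (1-bromo-3-methylbut-2-ene), CC(C)=CCBr
Why: Williamson O-prenylation of the chelated phenol under forcing carbonate conditions, where the allylic bromide in a dipolar solvent should give O- and not C-alkylation.

**Step 4**
Reactants: 4 1-[4-isopropoxy-2-(methoxymethoxy)-6-(3-methylbut-2-enyloxy)phenyl]ethanone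
Product: 7 1-[6-hydroxy-4-isopropoxy-2-(methoxymethoxy)-3-(3-methylbut-2-enyl)phenyl]ethanone, via ortho-dienone 5 (not isolated), via para-dienone 6 (not isolated)
Conditions: N,N-diethylaniline, 200 °C, sealed tube
Reagents that add atoms: none
Why: Tandem aromatic Claisen/Cope rearrangement (para-Claisen), in which a [3,3] shift to the ortho carbon gives dienone 5, a second [3,3] shift relays the allyl unit to the para carbon (dienone 6) and enolisation follows, so the prenyl group should arrive un-inverted between the two alkoxy groups and the phenol is regenerated next to the free ring position, as known for 2-prenyloxy-4,6-dialkoxyacetophenones.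

**Step 5**
Reactants: 7 1-[6-hydroxy-4-isopropoxy-2-(methoxymethoxy)-3-(3-methylbut-2-enyl)phenyl]ethanone
Product: 8 1-[2-hydroxy-3-iodo-4-isopropoxy-6-(methoxymethoxy)-5-(3-methylbut-2-enyl)phenyl]ethanone
Conditions: NIS (1.05 equiv), DMF, 0 °C to rt, dark
Reagents that add atoms: N-iodosuccinimide, O=C1CCC(=O)N1I
Why: Electrophilic aromatic iodination at the only free ring position, which is ortho to the free phenol and to the isopropoxy group, so the arene should react faster than the prenyl double bond, which has no free hydroxyl neighbour to trap an iodonium ion.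

**Step 6**
Reactants: 9 2,4,5-trihydroxybenzaldehyde
Product: 10 2-hydroxy-4,5-bis(triisopropylsilyloxy)benzaldehyde
Conditions: TIPSCl (2.2 equiv), imidazole, DMF, 0 °C to rt
Reagents that add atoms: chlorotriisopropylsilane, CC(C)[Si](Cl)(C(C)C)C(C)C
Why: Silyl ether formation, in which the 4- and 5-hydroxyls should react while the 2-hydroxyl, hydrogen-bonded to the aldehyde, stays free.

**Step 7**
Reactants: 10 2-hydroxy-4,5-bis(triisopropylsilyloxy)benzaldehyde
Product: 11 2-(methoxymethoxy)-4,5-bis(triisopropylsilyloxy)benzaldehyde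
Conditions: MOMCl, iPr2NEt, CH2Cl2, 40 °C
Reagents that add atoms: chloromethyl methyl ether, COCCl
Why: MOM acetal formation on the remaining chelated phenol, which gives the 2-oxygen a group that is orthogonal to the silyl ethers and can later be removed together with the MOM group of ring A.

**Step 8**
Reactants: 11 2-(methoxymethoxy)-4,5-bis(triisopropylsilyloxy)benzaldehyde
Product: 12 2-(methoxymethoxy)-4,5-bis(triisopropylsilyloxy)benzoic acid
Conditions: NaClO2, NaH2PO4, 2-methyl-2-butene, t-BuOH/THF/H2O, rt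
Reagents that add atoms: sodium chlorite, [Na+].[O-]Cl=O
Why: Pinnick oxidation of the aldehyde to the acid in a buffered medium that should leave the MOM acetal and the aryl silyl ethers intact, with 2-methyl-2-butene trapping the hypochlorous acid.

**Step 9**
Reactants: 13 3-methylbuta-1,2-diene
Product: 15 1,2-dibromo-3-methylbut-2-ene, via 2,3-dibromo-3-methylbut-1-ene 14 (not isolated)
Conditions: Br2 (1.0 equiv), CH2Cl2, −78 °C to rt
Reagents that add atoms: bromine, BrBr
Why: Electrophilic addition of bromine to the more substituted double bond of the allene should give the tertiary allylic dibromide 14, which equilibrates by allylic shift of bromide to the primary bromide with the tetrasubstituted double bond (either allylic isomer would give the same product in step 11).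

**Step 10**
Reactants: 8 1-[2-hydroxy-3-iodo-4-isopropoxy-6-(methoxymethoxy)-5-(3-methylbut-2-enyl)phenyl]ethanone, 12 2-(methoxymethoxy)-4,5-bis(triisopropylsilyloxy)benzoic acid
Product: 17 1-[2-hydroxy-3-iodo-4-isopropoxy-6-(methoxymethoxy)-5-(3-methylbut-2-enyl)phenyl]-3-[2-(methoxymethoxy)-4,5-bis(triisopropylsilyloxy)phenyl]propane-1,3-dione, via acyl imidazolide 16 (not isolated)
Conditions: 12, CDI, THF, rt; then added to 8, LiN(SiMe3)2 (3.3 equiv), THF, −78 °C to rt; AcOH quench
Reagents that add atoms: none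
Why: Claisen-type C-acylation of the lithium enolate of the o-hydroxyacetophenone polyanion (the enolate variant of the Baker–Venkataraman route), in which the acyl imidazolide 16 avoids an acid chloride next to the MOM acetal and any O-acylated phenol should be carried to the same diketone by acyl transfer under the excess base.

**Step 11**
Reactants: 17 1-[2-hydroxy-3-iodo-4-isopropoxy-6-(methoxymethoxy)-5-(3-methylbut-2-enyl)phenyl]-3-[2-(methoxymethoxy)-4,5-bis(triisopropylsilyloxy)phenyl]propane-1,3-dione, 15 1,2-dibromo-3-methylbut-2-ene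
Product: 18 2-(2-bromo-3-methylbut-2-enyl)-1-[2-hydroxy-3-iodo-4-isopropoxy-6-(methoxymethoxy)-5-(3-methylbut-2-enyl)phenyl]-3-[2-(methoxymethoxy)-4,5-bis(triisopropylsilyloxy)phenyl]propane-1,3-dione
Conditions: K2CO3, acetone, 40 °C
Reagents that add atoms: none
Why: C-alkylation of the 1,3-diketone at its central carbon by the primary allylic bromide (soft enolate, soft electrophile), in which the alkenyl bromide is inert to substitution and the hindered, chelated phenol should not compete.

**Step 12**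
Reactants: 18 2-(2-bromo-3-methylbut-2-enyl)-1-[2-hydroxy-3-iodo-4-isopropoxy-6-(methoxymethoxy)-5-(3-methylbut-2-enyl)phenyl]-3-[2-(methoxymethoxy)-4,5-bis(triisopropylsilyloxy)phenyl]propane-1,3-dione
Product: 20 3-(2-bromo-3-methylbut-2-enyl)-8-iodo-7-isopropoxy-5-(methoxymethoxy)-2-[2-(methoxymethoxy)-4,5-bis(triisopropylsilyloxy)phenyl]-6-(3-methylbut-2-enyl)chromen-4-one, via 2-hydroxyflavanone hemiketal 19 (not isolated)
Conditions: PPTS (0.3 equiv), toluene, 4 Å MS, 80 °C
Reagents that add atoms: none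
Why: Acid-catalysed cyclodehydration of the 2-alkyl-1,3-diketone through hemiketal 19, in which only the phenol next to iodine is free and so alone can become O1, while the weak acid should spare both MOM acetals and the silyl ethers.

**Step 13**
Reactants: 20 3-(2-bromo-3-methylbut-2-enyl)-8-iodo-7-isopropoxy-5-(methoxymethoxy)-2-[2-(methoxymethoxy)-4,5-bis(triisopropylsilyloxy)phenyl]-6-(3-methylbut-2-enyl)chromen-4-one
Product: 22 3-(2-bromo-3-methylbut-2-enyl)-8-ethynyl-7-isopropoxy-5-(methoxymethoxy)-2-[2-(methoxymethoxy)-4,5-bis(triisopropylsilyloxy)phenyl]-6-(3-methylbut-2-enyl)chromen-4-one, via trimethylsilylalkyne 21 (not isolated)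
Conditions: ethynyltrimethylsilane, PdCl2(PPh3)2 (5 mol %), CuI (10 mol %), Et3N, THF, 50 °C; then K2CO3 (0.3 equiv), MeOH, 0 °C
Reagents that add atoms: ethynyltrimethylsilane, C#C[Si](C)(C)C
Why: Sonogashira coupling at the aryl iodide, which should undergo oxidative addition far faster than the hindered tetrasubstituted alkenyl bromide, followed in the same flask by brief carbonate-catalysed methanolysis of the C–Si bond of 21.

**Step 14**
Reactants: 22 3-(2-bromo-3-methylbut-2-enyl)-8-ethynyl-7-isopropoxy-5-(methoxymethoxy)-2-[2-(methoxymethoxy)-4,5-bis(triisopropylsilyloxy)phenyl]-6-(3-methylbut-2-enyl)chromen-4-one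
Product: 24 3-(2-bromo-3-methylbut-2-enyl)-5-(methoxymethoxy)-2-[2-(methoxymethoxy)-4,5-bis(triisopropylsilyloxy)phenyl]-8,8-dimethyl-6-(3-methylbut-2-enyl)-4H,8H-pyrano[2,3-f]chromen-4-one, via oxocarbenium alkenylplatinate zwitterion 23 (not isolated)
Conditions: PtI4 (10 mol %), MeCN, 100 °C, sealed tube, argon
Reagents that add atoms: none
Why: Proposed new method: PtI4 should bind the terminal alkyne and slip toward its terminus so that positive charge builds on the internal carbon at C8 (stabilised by O1, O7 and O5 of ring A); the tertiary C–H of the O7 isopropyl group lies 1,5 to this carbon and should be delivered to it as hydride through a six-membered transition state, giving the oxocarbenium/(Z)-alkenylplatinate zwitterion 23. After rotation about the aryl–alkenyl bond the platinum-bearing carbon (the former alkyne terminus) should attack the oxocarbenium carbon (the former isopropyl methine) with release of PtI4, which forms the new C–C bond, keeps the C=C bond and makes the step a pure isomerisation. The closest known reaction type is the PtI4-catalysed hydride-transfer cyclisation (alpha-alkenylation) of terminal alkynes onto C–H bonds next to the oxygen of saturated cyclic ethers, together with the PtCl2-catalysed cycloisomerisation of 1-alkyl-2-ethynylbenzenes to indenes; an aryl isopropyl ether as hydride donor across an arene tether has not been shown. The pyran ring closes in a 6-endo-trig mode with respect to the C=O+ bond, and no stereocentre is formed. The step needs hydride transfer to outrun 5-endo attack of O7 on the bound alkyne (which would end in loss or shift of the isopropyl group) and hydration, and needs closure at the platinum-bearing carbon (six-membered ring) and not at the benzylic carbon (five-membered ring): the oxygen-activated tertiary C–H held 1,5, the poor leaving ability of a secondary alkyl cation, the dry medium and the polarised C–Pt bond should secure this. The MOM group on O5 keeps platinum away from the 5-hydroxy-4-oxo chelate site and keeps a free 5-hydroxyl from adding to the prenyl group.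

**Step 15**
Reactants: 24 3-(2-bromo-3-methylbut-2-enyl)-5-(methoxymethoxy)-2-[2-(methoxymethoxy)-4,5-bis(triisopropylsilyloxy)phenyl]-8,8-dimethyl-6-(3-methylbut-2-enyl)-4H,8H-pyrano[2,3-f]chromen-4-one
Product: 25 3-(2-bromo-3-methylbut-2-enyl)-5-hydroxy-2-[2-hydroxy-4,5-bis(triisopropylsilyloxy)phenyl]-8,8-dimethyl-6-(3-methylbut-2-enyl)-4H,8H-pyrano[2,3-f]chromen-4-one
Conditions: 3 M aq. HCl, MeOH/THF, 45 °C
Reagents that add atoms: none
Why: Acid-catalysed acetal exchange with methanol (MOM cleavage) should free the 5- and 2′-hydroxyls before any enol ether is present, while aryl triisopropylsilyl ethers, the chromene, the prenyl group and the alkenyl bromide tolerate these conditions.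

**Step 16**
Reactants: 25 3-(2-bromo-3-methylbut-2-enyl)-5-hydroxy-2-[2-hydroxy-4,5-bis(triisopropylsilyloxy)phenyl]-8,8-dimethyl-6-(3-methylbut-2-enyl)-4H,8H-pyrano[2,3-f]chromen-4-one
Product: 26 4′,5′-bis-O-(triisopropylsilyl)isocycloheterophyllin
Conditions: CuI (20 mol %), 1,10-phenanthroline (40 mol %), Cs2CO3 (2.5 equiv), dioxane, 90 °C
Reagents that add atoms: none
Why: Intramolecular Ullmann-type O-vinylation (copper-catalysed C–O coupling of a phenoxide with an alkenyl bromide), in which only the 2′-phenoxide can reach the C–Br carbon (seven-membered ring), the chelated 5-hydroxyl cannot, and substitution at the sp2 carbon should leave the double bond exocyclic as the isopropylidene enol ether.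

**Step 17**
Reactants: 26 4′,5′-bis-O-(triisopropylsilyl)isocycloheterophyllin
Product: 27 isocycloheterophyllin
Conditions: Bu4NF (2.5 equiv), AcOH (2.5 equiv), THF, 0 °C, argon
Reagents that add atoms: none
Why: Fluoride-mediated cleavage of the two aryl silyl ethers, buffered with acetic acid to protect the catechol, should leave the acid-sensitive enol ether, the chromene and the prenyl group untouched.

**Compound list**

1 | 2,4,6-trihydroxyacetophenone | CC(=O)c1c(O)cc(O)cc1O | starting material
2 | 1-(2,6-dihydroxy-4-isopropoxyphenyl)ethanone | CC(=O)c1c(O)cc(OC(C)C)cc1O | intermediate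
3 | 1-[2-hydroxy-4-isopropoxy-6-(methoxymethoxy)phenyl]ethanone | CC(=O)c1c(O)cc(OC(C)C)cc1OCOC | intermediate
4 | 1-[4-isopropoxy-2-(methoxymethoxy)-6-(3-methylbut-2-enyloxy)phenyl]ethanone | CC(=O)c1c(OCC=C(C)C)cc(OC(C)C)cc1OCOC | intermediate
5 | 2-acetyl-5-isopropoxy-3-(methoxymethoxy)-6-(2-methylbut-3-en-2-yl)cyclohexa-2,4-dien-1-one (ortho-dienone, racemic) | CC(=O)C1=C(OCOC)C=C(OC(C)C)C(C(C)(C)C=C)C1=O | intermediate
6 | 2-acetyl-5-isopropoxy-3-(methoxymethoxy)-4-(3-methylbut-2-enyl)cyclohexa-2,5-dien-1-one (para-dienone, racemic) | CC(=O)C1=C(OCOC)C(CC=C(C)C)C(OC(C)C)=CC1=O | intermediate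
7 | 1-[6-hydroxy-4-isopropoxy-2-(methoxymethoxy)-3-(3-methylbut-2-enyl)phenyl]ethanone | CC(=O)c1c(O)cc(OC(C)C)c(CC=C(C)C)c1OCOC | intermediate
8 | 1-[2-hydroxy-3-iodo-4-isopropoxy-6-(methoxymethoxy)-5-(3-methylbut-2-enyl)phenyl]ethanone | CC(=O)c1c(O)c(I)c(OC(C)C)c(CC=C(C)C)c1OCOC | intermediate
9 | 2,4,5-trihydroxybenzaldehyde | O=Cc1cc(O)c(O)cc1O | starting material
10 | 2-hydroxy-4,5-bis(triisopropylsilyloxy)benzaldehyde | O=Cc1cc(O[Si](C(C)C)(C(C)C)C(C)C)c(O[Si](C(C)C)(C(C)C)C(C)C)cc1O | intermediate
11 | 2-(methoxymethoxy)-4,5-bis(triisopropylsilyloxy)benzaldehyde | O=Cc1cc(O[Si](C(C)C)(C(C)C)C(C)C)c(O[Si](C(C)C)(C(C)C)C(C)C)cc1OCOC | intermediate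
12 | 2-(methoxymethoxy)-4,5-bis(triisopropylsilyloxy)benzoic acid | OC(=O)c1cc(O[Si](C(C)C)(C(C)C)C(C)C)c(O[Si](C(C)C)(C(C)C)C(C)C)cc1OCOC | intermediate
13 | 3-methylbuta-1,2-diene | CC(C)=C=C | starting material
14 | 2,3-dibromo-3-methylbut-1-ene | C=C(Br)C(C)(C)Br | intermediate
15 | 1,2-dibromo-3-methylbut-2-ene | BrCC(Br)=C(C)C | intermediate
16 | 1-[2-(methoxymethoxy)-4,5-bis(triisopropylsilyloxy)benzoyl]imidazole (acyl imidazolide) | COCOc1cc(O[Si](C(C)C)(C(C)C)C(C)C)c(O[Si](C(C)C)(C(C)C)C(C)C)cc1C(=O)n1ccnc1 | intermediate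
17 | 1-[2-hydroxy-3-iodo-4-isopropoxy-6-(methoxymethoxy)-5-(3-methylbut-2-enyl)phenyl]-3-[2-(methoxymethoxy)-4,5-bis(triisopropylsilyloxy)phenyl]propane-1,3-dione | CC(C)=CCc1c(OCOC)c(C(=O)CC(=O)c2cc(O[Si](C(C)C)(C(C)C)C(C)C)c(O[Si](C(C)C)(C(C)C)C(C)C)cc2OCOC)c(O)c(I)c1OC(C)C | intermediate
18 | 2-(2-bromo-3-methylbut-2-enyl) derivative of 17 (racemic) | CC(C)=CCc1c(OCOC)c(C(=O)C(CC(Br)=C(C)C)C(=O)c2cc(O[Si](C(C)C)(C(C)C)C(C)C)c(O[Si](C(C)C)(C(C)C)C(C)C)cc2OCOC)c(O)c(I)c1OC(C)C | intermediate
19 | 3-(2-bromo-3-methylbut-2-enyl)-2-hydroxy-8-iodo-7-isopropoxy-5-(methoxymethoxy)-2-[2-(methoxymethoxy)-4,5-bis(triisopropylsilyloxy)phenyl]-6-(3-methylbut-2-enyl)chroman-4-one (hemiketal, diastereomer mixture) | CC(C)=CCc1c(OCOC)c2C(=O)C(CC(Br)=C(C)C)C(O)(c3cc(O[Si](C(C)C)(C(C)C)C(C)C)c(O[Si](C(C)C)(C(C)C)C(C)C)cc3OCOC)Oc2c(I)c1OC(C)C | intermediate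
20 | 3-(2-bromo-3-methylbut-2-enyl)-8-iodo-7-isopropoxy-5-(methoxymethoxy)-2-[2-(methoxymethoxy)-4,5-bis(triisopropylsilyloxy)phenyl]-6-(3-methylbut-2-enyl)chromen-4-one | CC(C)=CCc1c(OCOC)c2c(=O)c(CC(Br)=C(C)C)c(-c3cc(O[Si](C(C)C)(C(C)C)C(C)C)c(O[Si](C(C)C)(C(C)C)C(C)C)cc3OCOC)oc2c(I)c1OC(C)C | intermediate
21 | 8-[(trimethylsilyl)ethynyl] analogue of 20 | CC(C)=CCc1c(OCOC)c2c(=O)c(CC(Br)=C(C)C)c(-c3cc(O[Si](C(C)C)(C(C)C)C(C)C)c(O[Si](C(C)C)(C(C)C)C(C)C)cc3OCOC)oc2c(C#C[Si](C)(C)C)c1OC(C)C | intermediate
22 | 3-(2-bromo-3-methylbut-2-enyl)-8-ethynyl-7-isopropoxy-5-(methoxymethoxy)-2-[2-(methoxymethoxy)-4,5-bis(triisopropylsilyloxy)phenyl]-6-(3-methylbut-2-enyl)chromen-4-one | CC(C)=CCc1c(OCOC)c2c(=O)c(CC(Br)=C(C)C)c(-c3cc(O[Si](C(C)C)(C(C)C)C(C)C)c(O[Si](C(C)C)(C(C)C)C(C)C)cc3OCOC)oc2c(C#C)c1OC(C)C | intermediate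
23 | zwitterion of 22 after hydride shift: O7 as propan-2-ylidene oxonium, C8 bearing a (Z)-2-(tetraiodoplatinato)ethenyl group | CC(C)=CCc1c(OCOC)c2c(=O)c(CC(Br)=C(C)C)c(-c3cc(O[Si](C(C)C)(C(C)C)C(C)C)c(O[Si](C(C)C)(C(C)C)C(C)C)cc3OCOC)oc2c(/C=C\[Pt-](I)(I)(I)I)c1[O+]=C(C)C | intermediate
24 | 3-(2-bromo-3-methylbut-2-enyl)-5-(methoxymethoxy)-2-[2-(methoxymethoxy)-4,5-bis(triisopropylsilyloxy)phenyl]-8,8-dimethyl-6-(3-methylbut-2-enyl)-4H,8H-pyrano[2,3-f]chromen-4-one | CC(C)=CCc1c(OCOC)c2c(=O)c(CC(Br)=C(C)C)c(-c3cc(O[Si](C(C)C)(C(C)C)C(C)C)c(O[Si](C(C)C)(C(C)C)C(C)C)cc3OCOC)oc2c2C=CC(C)(C)Oc12 | intermediate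
25 | 3-(2-bromo-3-methylbut-2-enyl)-5-hydroxy-2-[2-hydroxy-4,5-bis(triisopropylsilyloxy)phenyl]-8,8-dimethyl-6-(3-methylbut-2-enyl)-4H,8H-pyrano[2,3-f]chromen-4-one | CC(C)=CCc1c(O)c2c(=O)c(CC(Br)=C(C)C)c(-c3cc(O[Si](C(C)C)(C(C)C)C(C)C)c(O[Si](C(C)C)(C(C)C)C(C)C)cc3O)oc2c2C=CC(C)(C)Oc12 | intermediate
26 | 4′,5′-bis-O-(triisopropylsilyl)isocycloheterophyllin | CC(C)=CCc1c(O)c2c(=O)c3c(oc2c2C=CC(C)(C)Oc12)-c1cc(O[Si](C(C)C)(C(C)C)C(C)C)c(O[Si](C(C)C)(C(C)C)C(C)C)cc1OC(=C(C)C)C3 | intermediate
27 | isocycloheterophyllin | CC(C)=CCc1c(O)c2c(=O)c3c(oc2c2C=CC(C)(C)Oc12)-c1cc(O)c(O)cc1OC(=C(C)C)C3 | target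

**Totals and risks**

Total step count: 17. Longest linear sequence: 13 (steps 1–5 and 10–17).

Steps most likely to fail:

Step 14 (proposed new method). Hydride transfer may lose to 5-endo attack of O7 on the platinum-bound alkyne with loss of the isopropyl group, or the catalyst may be tied up by the substrate. The fallback sets out from 22 and comes back at 24, closing the same bond by known carbenoid chemistry. Gold-catalysed Markovnikov hydration of the alkyne (Ph3PAuNTf2, aqueous dioxane) would give the 8-acetylflavone F1. Trifluoroacetylation of its lithium enolate (LiN(SiMe3)2, CF3CO2CH2CF3) would give the trifluoroacetyl diketone F2, which is not isolated. Diazo transfer with loss of the trifluoroacetyl group (MsN3, Et3N) would give the diazomethyl ketone F3. Rh2(OAc)4-catalysed intramolecular carbenoid insertion into the tertiary C–H next to O7 would give the 2,2-dimethylchroman-4-one F4. NaBH4 would reduce the aryl ketone (the chromone carbonyl is inert) to the chromanol F5, and dehydration (PPTS, toluene) would give 24.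

Step 16. Oxidative addition at the tetrasubstituted alkenyl bromide may be too slow, copper may be sequestered by the 5-hydroxy-4-oxo chelate, or silyl groups may be lost under hot carbonate. The fallback sets out from 25 and comes back at 26 with the polarity reversed. Miyaura borylation of the alkenyl bromide (PdCl2(dppf), B2pin2, KOAc, dioxane) would give the alkenylboronate F6, and Chan–Lam oxidative coupling with the 2′-hydroxyl (Cu(OAc)2, pyridine, air, rt) would close the oxepine to 26.

Step 5. Iodonium formation at the prenyl double bond, with capture by the neighbouring acetal oxygen, may compete with ring iodination. The fallback sets out from 3 and comes back at 8 by changing the order of events. Iodination of 3 ortho to its free hydroxyl (NIS, DMF) would give the iodophenol F7, and O-prenylation (prenyl bromide, K2CO3) would give the ether F8. Heating as in step 4, now with both ortho positions blocked, can only deliver the prenyl group to the para carbon and would give 8.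

**Further compounds**

F1 | step 14 | 8-acetyl-3-(2-bromo-3-methylbut-2-enyl)-7-isopropoxy-5-(methoxymethoxy)-2-[2-(methoxymethoxy)-4,5-bis(triisopropylsilyloxy)phenyl]-6-(3-methylbut-2-enyl)chromen-4-one | CC(C)=CCc1c(OCOC)c2c(=O)c(CC(Br)=C(C)C)c(-c3cc(O[Si](C(C)C)(C(C)C)C(C)C)c(O[Si](C(C)C)(C(C)C)C(C)C)cc3OCOC)oc2c(C(C)=O)c1OC(C)C
F2 | step 14 | 8-(4,4,4-trifluoro-3-oxobutanoyl) analogue of F1 | CC(C)=CCc1c(OCOC)c2c(=O)c(CC(Br)=C(C)C)c(-c3cc(O[Si](C(C)C)(C(C)C)C(C)C)c(O[Si](C(C)C)(C(C)C)C(C)C)cc3OCOC)oc2c(C(=O)CC(=O)C(F)(F)F)c1OC(C)C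
F3 | step 14 | 8-(2-diazoacetyl) analogue of F1 | CC(C)=CCc1c(OCOC)c2c(=O)c(CC(Br)=C(C)C)c(-c3cc(O[Si](C(C)C)(C(C)C)C(C)C)c(O[Si](C(C)C)(C(C)C)C(C)C)cc3OCOC)oc2c(C(=O)C=[N+]=[N-])c1OC(C)C
F4 | step 14 | 9,10-dihydro-10-oxo analogue of 24 (2,2-dimethylchroman-4-one fused at O7/C8) | CC(C)=CCc1c(OCOC)c2c(=O)c(CC(Br)=C(C)C)c(-c3cc(O[Si](C(C)C)(C(C)C)C(C)C)c(O[Si](C(C)C)(C(C)C)C(C)C)cc3OCOC)oc2c2C(=O)CC(C)(C)Oc12
F5 | step 14 | 9,10-dihydro-10-hydroxy analogue of 24 (racemic chromanol) | CC(C)=CCc1c(OCOC)c2c(=O)c(CC(Br)=C(C)C)c(-c3cc(O[Si](C(C)C)(C(C)C)C(C)C)c(O[Si](C(C)C)(C(C)C)C(C)C)cc3OCOC)oc2c2C(O)CC(C)(C)Oc12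
F6 | step 16 | analogue of 25 with the alkenyl bromide replaced by a pinacol boronate | CC(C)=CCc1c(O)c2c(=O)c(CC(B4OC(C)(C)C(C)(C)O4)=C(C)C)c(-c3cc(O[Si](C(C)C)(C(C)C)C(C)C)c(O[Si](C(C)C)(C(C)C)C(C)C)cc3O)oc2c2C=CC(C)(C)Oc12
F7 | step 5 | 1-[2-hydroxy-3-iodo-4-isopropoxy-6-(methoxymethoxy)phenyl]ethanone | CC(=O)c1c(O)c(I)c(OC(C)C)cc1OCOC
F8 | step 5 | 1-[3-iodo-4-isopropoxy-6-(methoxymethoxy)-2-(3-methylbut-2-enyloxy)phenyl]ethanone | CC(=O)c1c(OCC=C(C)C)c(I)c(OC(C)C)cc1OCOC
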